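## Analysis of the target

Compound 20 is a flavanone. Ring A (C4a, C5 to C8, C8a) carries a free hydroxyl at C5, a 3-methylbut-2-enyl (prenyl) group at C6 and a methoxy group at C7. Ring C (O1, C2, C3, C4, C4a, C8a) holds the C4 ketone, and the 4-hydroxyphenyl ring B sits on C2. C2 is the only stereocentre and is S. It is benzylic, bears O1 and lies β to the carbonyl, so base erases it by retro-oxa-Michael opening to the 2'-hydroxychalcone, and strong acid can erase it more slowly by ionising the C2–O1 bond. The prenyl alkene stands ortho to the C5 hydroxyl: acid can close the two onto each other to a dimethylchromane, and the alkene forbids hydrogenation or hydrogenolysis of protecting groups. Ring A is a phloroglucinol with three different oxygen functions (O1, the chelated 5-OH, 7-OMe), and its carbon substituent must sit at C6, not at the electronically similar C8. The synthesis therefore has two problems: one labile stereocentre and the regiochemistry of ring A. The plan rests on reading O1, C8a, C4a and C4 as an ortho-quinone methide that already carries an oxygen on its methide carbon C4 (a salicylaldehyde at the acetal level), and C3, C2 and ring B as a para-oxygenated styrene. Ring C is then a [4+2] adduct made under acid, where a 2-arylchromane keeps its configuration, at the price of one oxidation-level correction at C4.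

## Retrosynthetic reasoning

**20 to 19.** No skeletal bond is cut; the two phenols are masked as methoxymethyl ethers in 19. Acetal-type groups are chosen because they leave under acid alone. Base would open ring C and hydrogen would reduce the prenyl group. Exactly two phenols need masking, because the key step tolerates only one free phenol on ring A and none on ring B.

**19 to 18 to 17.** The C4 carbonyl is taken back to the benzylic alcohol 18 and this to the C4 methyl ether 17. C4 is a disposable centre. Its C–O bond is the most easily ionised bond of the molecule (the cation is stabilised by O1, the C5 oxygen and the C7 oxygen), so the ether can be exchanged under acidity too mild to touch the aryl acetals or the C2–O1 bond. The forward steps must do this without elimination to the chromene and then oxidise without base.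

**17 to 10, 13 and 14 (key disconnection).** The C3–C4 and O1–C2 bonds are cut together. This opens ring C into salicylaldehyde 10, styrene 13 and orthoformate 14, which supplies the C4 methoxy group by way of acetal 15 and quinone methide 16. The cut is placed here because both bonds flank the stereocentre, so C2 is created in the ring-forming event under a chiral acid. Cutting C2–O1 alone (chalcone cyclisation) or C2–aryl would put the stereocentre into a base-mediated or a separate reduction step. The forward reaction has to control the face of 16, the endo approach of 13, and the choice of the styrene over the prenyl alkene.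

**13 to 11.** The aryl acetal of 13 is traced to the commercial acetate 11 through phenolate 12, which is not isolated because the free vinylphenol polymerises.

**10 to 8.** The protecting groups are exchanged. In 10 the phenol next to the prenyl group is an acetal and the phenol next to the ring C–H is free; in 8 the first is free and the second is an acetate (via 9). This decides that O1 ends next to C8–H and the prenyl group at C6; the opposite pattern would give the 8-prenyl isomer.

**8 to 6.** The aryl–prenyl C–C bond is cut by an aromatic Claisen transform, through dienone 7. The ether oxygen of 6 has one free ortho carbon only, so the prenyl group can go to one place. The oxygen that carried the allyl group comes out as the free phenol, which is the one that must receive the acetal in the next step.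

**6 to 5 to 4 to 2 and 3.** The 1,1-dimethylallyl ether comes from the propargyl ether 5 by semihydrogenation. Compound 5 comes from 4 by acetylation of the second phenol, and 4 from the symmetric diol 2 and the tertiary propargylic chloride 3. Because 2 is symmetric, the first etherification raises no regiochemical question. It only has to stop at the monoether.

**2 to 1.** The two ortho methyl ethers of 1 are removed by chelation to the formyl group. This fixes the 7-methoxy group without a selective alkylation of a triol.

## Alternatives that were turned down

**Alternative 1: carbonylative three-component flavone annulation, then enantioselective reduction.**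
- Disconnection: C4a–C4, C4–C3 and O1–C2 at the flavone level, from 2-iodo-5-methoxybenzene-1,3-diol A1, carbon monoxide A2 and 1-ethynyl-4-(methoxymethoxy)benzene A3.
- Forward key step: PdCl2(dppf) in an amine solvent couples the three to an ortho-hydroxyaryl ynone that cyclises in the flask to flavone A4.
- For: this annulation is established chemistry, which the chosen key step is not. A1 is symmetric, so O1 and the 5-OH need not be told apart. The fragments are simpler than 10. On precedent and on convergence this alternative is stronger.
- Against: A4 has neither the stereocentre nor the prenyl group. C2 would come from an enantioselective 1,4-reduction of a poorly electrophilic, chelated vinylogous ester, with over-reduction at C4 as a side path. Hydrogenation-type methods also forbid an earlier prenyl group. Prenylation of the resulting 5-hydroxyflavanone then faces the C6/C8 choice. It needs either base, which opens ring C, or an O-allylation and sigmatropic sequence at temperatures where the flavanone racemises.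
- Comparison: the chosen route places the prenyl group unambiguously before ring C exists and sets C2 while the ring forms. Counting the late reduction and prenylation, the alternative is not shorter.

**Alternative 2: enantioselective carbene C–H insertion into the O1 benzyl ether.**
- Disconnection: C2–C3, from diazoketone A5, which carries the 4-silyloxybenzyl ether on the future O1.
- Forward key step: a chiral carboxylate dimer of divalent rhodium such as Rh2(PTTL)4, in the appropriate enantiomeric form, generates a carbene at C3 that inserts into a benzylic C–H bond, closing ring C and setting C2 in A6.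
- For: ring C is formed directly at the ketone level, so only two deprotections follow. That endgame is shorter than the chosen one, which needs an oxidation-level correction.
- Against: the carbene is of the unselective acceptor-only type. It must form a six-membered ring, while the lone pair of O1 sits in position for a five-membered oxonium ylide and a benzyl shift to a benzofuranone. Ring B invites cycloheptatriene formation and the prenyl alkene invites cyclopropanation. A5 requires a diazoacetyl group on a fully substituted ring between two ortho oxygen substituents, with the prenyl group already present. The 5-acetate of A6 must finally be removed under conditions that endanger C2.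
- Comparison: in the chosen key step O1 is the nucleophile that is meant to react and the precursor is an aldehyde. The chemoselectivity risk of the alternative becomes a stereoselectivity risk in the chosen route, which a catalyst screen can address.

**Alternative 3: ring A by Claisen condensation of a chain that carries ring C.**
- Disconnection: C4a–C5, from the dihydropyranone keto ester A7, in which ring C and C2 are already present.
- Forward key step: a mild base such as Mg(OMe)2 enolises the chain at C8, and the vinylogous enolate attacks the terminal ester through C4a. Ring A closes and tautomerises to the 5,7-diol A8.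
- For: the prenyl group is fixed at C6 by the chain, so there is no C6/C8 question. C2 can be set early by a well-established asymmetric hetero-Diels–Alder reaction. On both points the alternative is as strong as or stronger than the chosen route.
- Against: the condensation needs base on a ring whose C2–O1 bond is β to a carbonyl, so E1cB opening racemises C2. O-acylation and other aldol modes compete. The polycarbonyl chain must be assembled in several C–C bond-forming steps. A8 still lacks the 7-methyl group, so a selective methylation follows.
- Comparison: the chosen route buys ring A as an arene and handles C2 only under acidic or neutral conditions after it is made. It is the shorter of the two.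

Key step: step 8

## Route

Assumption: the sense of induction of the chiral acid in step 8 cannot be assigned in advance; the enantiomer that gives (2S,4S)-17 is taken to be found in a first screen, both enantiomers of the acid being available.

Step 1
Reactants: 1 2,4,6-trimethoxybenzaldehyde
Product: 2 2,6-dihydroxy-4-methoxybenzaldehyde
Conditions: AlCl3 (4 equiv), CH2Cl2, 0 °C to rt; then ice-cold 1 M HCl
Reagents that add atoms: none
Why: Chelation-directed Lewis acid ether cleavage: AlCl3 bound to the formyl oxygen activates only the two ortho methoxy groups and chloride removes their methyl groups, while the para methoxy group cannot chelate and stays, so the 7-OMe pattern of ring A is fixed without a selectivity question.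

Step 2
Reactants: 2 2,6-dihydroxy-4-methoxybenzaldehyde, 3 3-chloro-3-methylbut-1-yne
Product: 4 2-hydroxy-4-methoxy-6-[(2-methylbut-3-yn-2-yl)oxy]benzaldehyde
Conditions: 3 (1.05 equiv), DBU (1.1 equiv), CuCl2·2H2O (1 mol%), MeCN, −5 to 0 °C
Reagents that add atoms: none
Why: Copper-catalysed propargylic etherification of a phenoxide by a tertiary propargylic chloride; 2 is symmetric so either hydroxyl gives the same ether, and after one etherification the remaining hydroxyl is locked in the hydrogen bond to the formyl group and is a much weaker nucleophile, the same discrimination that leaves the chelated hydroxyl of 2,4-dihydroxybenzaldehydes untouched.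

Step 3
Reactants: 4 2-hydroxy-4-methoxy-6-[(2-methylbut-3-yn-2-yl)oxy]benzaldehyde
Product: 5 2-formyl-5-methoxy-3-[(2-methylbut-3-yn-2-yl)oxy]phenyl acetate
Conditions: Ac2O, pyridine, 4-(dimethylamino)pyridine (cat.), CH2Cl2, 0 °C to rt
Reagents that add atoms: acetic anhydride, CC(=O)OC(C)=O
Why: Acylation of the one remaining chelated phenol under nucleophilic catalysis; the acetate is a temporary label for the oxygen that is to become O1 and survives the neutral hydrogenation and the thermal rearrangement that follow.

Step 4
Reactants: 5 2-formyl-5-methoxy-3-[(2-methylbut-3-yn-2-yl)oxy]phenyl acetate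
Product: 6 2-formyl-5-methoxy-3-[(2-methylbut-3-en-2-yl)oxy]phenyl acetate
Conditions: H2 (1 atm), Pd/CaCO3 poisoned with Pb(OAc)2 (Lindlar catalyst), quinoline, EtOAc, rt
Reagents that add atoms: none
Why: Semihydrogenation of the terminal alkyne over the poisoned palladium catalyst stops at the alkene and leaves aldehyde, aryl acetate and arene alone; reducing before heating avoids the chromene that the propargyl ether itself would give.

Step 5
Reactants: 6 2-formyl-5-methoxy-3-[(2-methylbut-3-en-2-yl)oxy]phenyl acetate
Product: 8 2-formyl-3-hydroxy-5-methoxy-4-(3-methylbut-2-en-1-yl)phenyl acetate, via ortho-dienone 7 (not isolated)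
Conditions: PhMe, 120 °C, sealed tube
Reagents that add atoms: none
Why: Aromatic Claisen rearrangement: the [3,3] shift can end productively only on the one unsubstituted carbon ortho to the ether oxygen (the other bears the formyl group), the allyl unit is transposed so that the tertiary ether delivers the linear prenyl group, and enolisation of dienone 7 gives the phenol with the prenyl group between the new hydroxyl and the methoxy group, the future C6.

Step 6
Reactants: 8 2-formyl-3-hydroxy-5-methoxy-4-(3-methylbut-2-en-1-yl)phenyl acetate
Product: 10 6-hydroxy-4-methoxy-2-(methoxymethoxy)-3-(3-methylbut-2-en-1-yl)benzaldehyde, via MOM ether acetate 9 (not isolated)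
Conditions: MOMCl (1.5 equiv), i-Pr2NEt (2.5 equiv), CH2Cl2, 0 °C to rt; then MeOH, K2CO3, 0 °C to rt
Reagents that add atoms: chloromethyl methyl ether, COCCl
Why: O-alkylation of the phenol beside the prenyl group by the α-chloro ether under amine base, which does not disturb the aryl acetate, then base-catalysed transesterification of the activated aryl acetate by methanol in the same flask; the only free phenol of 10 is thus the one flanked by the ring C–H, the future O1.

Step 7
Reactants: 11 4-ethenylphenyl acetate
Product: 13 1-ethenyl-4-(methoxymethoxy)benzene, via potassium 4-vinylphenolate 12 (not isolated)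
Conditions: t-BuOK (1.05 equiv), THF, 0 °C; then MOMCl (1.2 equiv), 0 °C to rt
Reagents that add atoms: chloromethyl methyl ether, COCCl
Why: Alkoxide cleavage of the aryl ester gives the phenolate, which is alkylated in the flask (Williamson-type etherification), so the polymerisation-prone free vinylphenol is never isolated.

Step 8
Reactants: 10 6-hydroxy-4-methoxy-2-(methoxymethoxy)-3-(3-methylbut-2-en-1-yl)benzaldehyde, 13 1-ethenyl-4-(methoxymethoxy)benzene, 14 trimethyl orthoformate
Product: 17 (2S,4S)-4,7-dimethoxy-5-(methoxymethoxy)-2-[4-(methoxymethoxy)phenyl]-6-(3-methylbut-2-en-1-yl)-3,4-dihydro-2H-chromene, via dimethyl acetal 15 (not isolated), via methoxy quinone methide 16 (not isolated)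
Conditions: 13 (2.5 equiv), 14 (1.5 equiv), (R)- or (S)-3,3'-bis(2,4,6-triisopropylphenyl)-1,1'-binaphthyl-2,2'-diyl hydrogen phosphate (10 mol%, hand from screen), 5 Å molecular sieves, PhMe, −20 to 0 °C; then Et3N
Reagents that add atoms: none
Why: Proposed new method: the acid and 14 turn aldehyde 10 into dimethyl acetal 15, which loses methanol to the C4-methoxy ortho-quinone methide 16, held in the chiral pocket as a hydrogen-bonded ion pair with the phosphate; the CH2 terminus of styrene 13 then attacks C4 while the positive charge growing at C2, stabilised by the para methoxymethoxy group, is captured by O1, an asynchronous inverse-electron-demand oxa-Diels-Alder reaction. The closest known reaction types are the racemic Lewis-acid three-component coupling of salicylaldehydes, orthoformates and alkenes to cis-4-methoxychromans and the chiral phosphoric-acid-catalysed [4+2] cycloadditions of ortho-quinone methides with styrenes; the enantioselective version on an acetal-derived, C4-oxygenated quinone methide has not been shown. Ring C closes as a six-membered ring in this single [4+2] event, C3–C4 bond first and O1–C2 bond second. C4 is set by the catalyst, whose 3,3'-aryl groups leave one face of the bound quinone methide open, and C2 is set relative to C4 by the endo approach of the styrene aryl group, which places the C2 aryl and C4 methoxy groups cis, so the S configuration at C2 depends on facial and endo selectivity together. Chemoselectivity for 13 over the prenyl alkene should follow from the higher nucleophilicity of the para-oxygenated styrene, used in excess, and from the fact that the prenyl group cannot reach C4 of its own molecule; regioselectivity follows from the benzylic cation, and because 10 has a single free phenol, O1 can only be the oxygen next to C8–H, which puts the prenyl group at C6. The sieves take up the methanol, and the cold, amine-quenched work-up should keep C4 from epimerising, so that any trans isomer, which would carry the opposite C2 configuration, can still be removed by chromatography.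

Step 9
Reactants: 17 (2S,4S)-4,7-dimethoxy-5-(methoxymethoxy)-2-[4-(methoxymethoxy)phenyl]-6-(3-methylbut-2-en-1-yl)-3,4-dihydro-2H-chromene
Product: 18 (2S)-7-methoxy-5-(methoxymethoxy)-2-[4-(methoxymethoxy)phenyl]-6-(3-methylbut-2-en-1-yl)-3,4-dihydro-2H-chromen-4-ol (mixture of C4 epimers)
Conditions: pyridinium p-toluenesulfonate (0.2 equiv), acetone/H2O 4:1, 0.02 M, rt
Reagents that add atoms: water, O
Why: SN1 solvolysis: the C4–OMe bond ionises under very mild acid because the cation is stabilised by O1, the C5 oxygen and the C7 oxygen, and water in large excess captures it; the aryl methoxymethyl ethers and the C2–O1 bond, which has only one donor behind it, need stronger acid, so C2 is untouched and the C4 configuration does not matter.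

Step 10
Reactants: 18 (2S)-7-methoxy-5-(methoxymethoxy)-2-[4-(methoxymethoxy)phenyl]-6-(3-methylbut-2-en-1-yl)-3,4-dihydro-2H-chromen-4-ol (mixture of C4 epimers)
Product: 19 (2S)-7-methoxy-5-(methoxymethoxy)-2-[4-(methoxymethoxy)phenyl]-6-(3-methylbut-2-en-1-yl)-2,3-dihydro-4H-chromen-4-one
Conditions: Dess-Martin periodinane (1.3 equiv), NaHCO3 (5 equiv), CH2Cl2, 0 °C to rt
Reagents that add atoms: none
Why: Hypervalent iodine oxidation of a secondary benzylic alcohol to the aryl ketone under buffered, non-basic conditions; both C4 epimers converge, the alkene and acetals are inert, and no base is present that could open ring C at the new β-aryloxy ketone.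

Step 11
Reactants: 19 (2S)-7-methoxy-5-(methoxymethoxy)-2-[4-(methoxymethoxy)phenyl]-6-(3-methylbut-2-en-1-yl)-2,3-dihydro-4H-chromen-4-one
Product: 20 (2S)-5-hydroxy-2-(4-hydroxyphenyl)-7-methoxy-6-(3-methylbut-2-en-1-yl)-2,3-dihydro-4H-chromen-4-one
Conditions: conc. HCl (5 equiv), MeOH, 40 °C, short reaction time
Reagents that add atoms: none
Why: Acid-catalysed acetal exchange with methanol removes both methoxymethyl groups, the C5 one being activated by chelation to the C4 carbonyl; a flavanone keeps its C2 configuration in dilute protic acid at this temperature, and this deprotection is standard on prenylated flavanones and chalcones when kept short and mild.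

## Compound list

1 | 2,4,6-trimethoxybenzaldehyde | COc1cc(OC)c(C=O)c(OC)c1 | starting material
2 | 2,6-dihydroxy-4-methoxybenzaldehyde | COc1cc(O)c(C=O)c(O)c1 | intermediate
3 | 3-chloro-3-methylbut-1-yne | CC(C)(Cl)C#C | starting material
4 | 2-hydroxy-4-methoxy-6-[(2-methylbut-3-yn-2-yl)oxy]benzaldehyde | COc1cc(O)c(C=O)c(OC(C)(C)C#C)c1 | intermediate
5 | 2-formyl-5-methoxy-3-[(2-methylbut-3-yn-2-yl)oxy]phenyl acetate | COc1cc(OC(C)=O)c(C=O)c(OC(C)(C)C#C)c1 | intermediate
6 | 2-formyl-5-methoxy-3-[(2-methylbut-3-en-2-yl)oxy]phenyl acetate | COc1cc(OC(C)=O)c(C=O)c(OC(C)(C)C=C)c1 | intermediate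
7 | 2-formyl-5-methoxy-4-(3-methylbut-2-en-1-yl)-3-oxocyclohexa-1,5-dien-1-yl acetate (racemic ortho-dienone, not isolated) | O=CC1=C(OC(C)=O)C=C(OC)C(CC=C(C)C)C1=O | intermediate
8 | 2-formyl-3-hydroxy-5-methoxy-4-(3-methylbut-2-en-1-yl)phenyl acetate | COc1cc(OC(C)=O)c(C=O)c(O)c1CC=C(C)C | intermediate
9 | 2-formyl-5-methoxy-3-(methoxymethoxy)-4-(3-methylbut-2-en-1-yl)phenyl acetate (not isolated) | COc1cc(OC(C)=O)c(C=O)c(OCOC)c1CC=C(C)C | intermediate
10 | 6-hydroxy-4-methoxy-2-(methoxymethoxy)-3-(3-methylbut-2-en-1-yl)benzaldehyde | COc1cc(O)c(C=O)c(OCOC)c1CC=C(C)C | intermediate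
11 | 4-ethenylphenyl acetate (4-acetoxystyrene) | CC(=O)Oc1ccc(C=C)cc1 | starting material
12 | potassium 4-ethenylphenolate (not isolated) | C=Cc1ccc([O-])cc1.[K+] | intermediate
13 | 1-ethenyl-4-(methoxymethoxy)benzene | C=Cc1ccc(OCOC)cc1 | intermediate
14 | trimethyl orthoformate | COC(OC)OC | starting material
15 | 2-(dimethoxymethyl)-5-methoxy-3-(methoxymethoxy)-4-(3-methylbut-2-en-1-yl)phenol (not isolated) | COC(OC)c1c(O)cc(OC)c(CC=C(C)C)c1OCOC | intermediate
16 | (6E)-3-methoxy-5-(methoxymethoxy)-6-(methoxymethylidene)-4-(3-methylbut-2-en-1-yl)cyclohexa-2,4-dien-1-one (not isolated; drawn with the methoxy group anti to the ring carbonyl) | CO/C=C1/C(=O)C=C(OC)C(CC=C(C)C)=C1OCOC | intermediate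
17 | (2S,4S)-4,7-dimethoxy-5-(methoxymethoxy)-2-[4-(methoxymethoxy)phenyl]-6-(3-methylbut-2-en-1-yl)-3,4-dihydro-2H-chromene (2,4-cis) | COc1cc2c(c(OCOC)c1CC=C(C)C)[C@@H](OC)C[C@@H](c1ccc(OCOC)cc1)O2 | intermediate
18 | (2S)-7-methoxy-5-(methoxymethoxy)-2-[4-(methoxymethoxy)phenyl]-6-(3-methylbut-2-en-1-yl)-3,4-dihydro-2H-chromen-4-ol (mixture of C4 epimers) | COc1cc2c(c(OCOC)c1CC=C(C)C)C(O)C[C@@H](c1ccc(OCOC)cc1)O2 | intermediate
19 | (2S)-7-methoxy-5-(methoxymethoxy)-2-[4-(methoxymethoxy)phenyl]-6-(3-methylbut-2-en-1-yl)-2,3-dihydro-4H-chromen-4-one | COc1cc2c(c(OCOC)c1CC=C(C)C)C(=O)C[C@@H](c1ccc(OCOC)cc1)O2 | intermediate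
20 | (2S)-5-hydroxy-2-(4-hydroxyphenyl)-7-methoxy-6-(3-methylbut-2-en-1-yl)-2,3-dihydro-4H-chromen-4-one | COc1cc2c(c(O)c1CC=C(C)C)C(=O)C[C@@H](c1ccc(O)cc1)O2 | target

## Step count and uncertain steps

Total: 11 steps. Longest linear sequence: 10 steps (steps 1 to 6, then 8 to 11); step 7 is a one-step side branch.

**Step 8 (key step, new method).** Several processes could defeat it:
- The quinone methide is stabilised by three oxygen donors and may react sluggishly.
- Facial or endo selectivity may be insufficient. Either one lowers the enantiomeric purity at C2 once C4 is erased.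
- Acid may cause loss of a methoxymethyl group, cationic oligomerisation of the styrene, or attack of the quinone methide on the electron-rich ring of a second molecule.

A stronger acid of the same family (the N-triflyl phosphoramide) is the first variation. The fallback uses known chemistry and sets out from 10, 13 and 14. The three components are combined with Sc(OTf)3 (5 mol%) in CH2Cl2, the established racemic form of this coupling, to give the racemic cis-4-methoxyflavan F1. The conditions of steps 9 and 10 take it to the racemic flavan-4-ol F2 and the racemic ketone F3. F3 is then resolved kinetically by asymmetric transfer hydrogenation with RuCl(p-cymene)[(R,R)-TsDPEN] or its (S,S) enantiomer (TsDPEN = N-tosyl-1,2-diphenylethane-1,2-diamine) in HCO2H/Et3N, a known resolution of flavanones. The catalyst hand is chosen so that the (2R) ketone is reduced to the cis-(2R,4R)-flavan-4-ol F4 while the (2S) ketone is left. The route is rejoined at 19.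

**Step 9.** The C4 cation may lose a proton to give the chromene, or be captured by the nucleophilic C8 of a second molecule (hence the high dilution). Partial loss of the acetals is also possible. The fallback sets out from 17 and goes straight to 19 by oxidative cleavage of the electron-rich benzylic methyl ether with DDQ in CH2Cl2/pH 7 buffer. This removes hydride from C4 instead of ionising the C–O bond and makes no new compound. Its own risk is hydride abstraction at the prenyl CH2.

**Step 11.** The liberated 5-hydroxyl may add to the prenyl alkene under acid to form a dimethylchromane ring. The alkene may be hydrated, or C2 may slowly racemise, if the conditions must be forced to remove the unactivated acetal on ring B. The fallback changes the protecting group on ring B and sets out from 12, generated as in step 7.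
- 12 is silylated with TBSCl to tert-butyl(4-ethenylphenoxy)dimethylsilane F5.
- F5 replaces 13 in step 8 (with 10 and 14) to give the (2S,4S)-4-methoxyflavan silyl ether F6.
- Steps 9 and 10 give the flavan-4-ol F7 and the ketone F8.
- The chelation-activated C5 acetal of F8 is removed with pyridinium p-toluenesulfonate in MeOH at 40 °C, far milder than step 11, to give the 5-hydroxy ketone silyl ether F9.
- Et3N·3HF in THF cleaves the aryl silyl ether without base, and the route is rejoined at 20.

**Step 2.** Double etherification or incomplete conversion of the symmetric diol would lower the supply. The fallback sets out from 2. Direct C-alkylation of its phenoxide with 1-bromo-3-methylbut-2-ene (aqueous KOH, 0 °C) is a classical reaction of acylphloroglucinols and can give only one mono-C-prenyl isomer here, because of the symmetry. It should give 2,6-dihydroxy-4-methoxy-3-(3-methylbut-2-en-1-yl)benzaldehyde F10. Acetylation of its less hindered hydroxyl (Ac2O 1 equiv, pyridine, −20 °C) rejoins the route at 8. This is shorter but less clean, which is why it is the fallback.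

## Further compounds

F1 | step 8 | racemic cis-4,7-dimethoxy-5-(methoxymethoxy)-2-[4-(methoxymethoxy)phenyl]-6-(3-methylbut-2-en-1-yl)-3,4-dihydro-2H-chromene | COc1cc2c(c(OCOC)c1CC=C(C)C)[C@@H](OC)C[C@@H](c1ccc(OCOC)cc1)O2.COc1cc2c(c(OCOC)c1CC=C(C)C)[C@H](OC)C[C@H](c1ccc(OCOC)cc1)O2
F2 | step 8 | racemic 7-methoxy-5-(methoxymethoxy)-2-[4-(methoxymethoxy)phenyl]-6-(3-methylbut-2-en-1-yl)-3,4-dihydro-2H-chromen-4-ol (C4 epimers) | COc1cc2c(c(OCOC)c1CC=C(C)C)C(O)CC(c1ccc(OCOC)cc1)O2
F3 | step 8 | racemic 7-methoxy-5-(methoxymethoxy)-2-[4-(methoxymethoxy)phenyl]-6-(3-methylbut-2-en-1-yl)-2,3-dihydro-4H-chromen-4-one | COc1cc2c(c(OCOC)c1CC=C(C)C)C(=O)C[C@@H](c1ccc(OCOC)cc1)O2.COc1cc2c(c(OCOC)c1CC=C(C)C)C(=O)C[C@H](c1ccc(OCOC)cc1)O2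
F4 | step 8 | (2R,4R)-7-methoxy-5-(methoxymethoxy)-2-[4-(methoxymethoxy)phenyl]-6-(3-methylbut-2-en-1-yl)-3,4-dihydro-2H-chromen-4-ol (2,4-cis) | COc1cc2c(c(OCOC)c1CC=C(C)C)[C@H](O)C[C@H](c1ccc(OCOC)cc1)O2
F0 | step 9 | none | none
F5 | step 11 | tert-butyl(4-ethenylphenoxy)dimethylsilane | C=Cc1ccc(O[Si](C)(C)C(C)(C)C)cc1
F6 | step 11 | tert-butyl{4-[(2S,4S)-4,7-dimethoxy-5-(methoxymethoxy)-6-(3-methylbut-2-en-1-yl)-3,4-dihydro-2H-chromen-2-yl]phenoxy}dimethylsilane | COc1cc2c(c(OCOC)c1CC=C(C)C)[C@@H](OC)C[C@@H](c1ccc(O[Si](C)(C)C(C)(C)C)cc1)O2
F7 | step 11 | (2S)-2-{4-[(tert-butyldimethylsilyl)oxy]phenyl}-7-methoxy-5-(methoxymethoxy)-6-(3-methylbut-2-en-1-yl)-3,4-dihydro-2H-chromen-4-ol (C4 epimers) | COc1cc2c(c(OCOC)c1CC=C(C)C)C(O)C[C@@H](c1ccc(O[Si](C)(C)C(C)(C)C)cc1)O2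
F8 | step 11 | (2S)-2-{4-[(tert-butyldimethylsilyl)oxy]phenyl}-7-methoxy-5-(methoxymethoxy)-6-(3-methylbut-2-en-1-yl)-2,3-dihydro-4H-chromen-4-one | COc1cc2c(c(OCOC)c1CC=C(C)C)C(=O)C[C@@H](c1ccc(O[Si](C)(C)C(C)(C)C)cc1)O2
F9 | step 11 | (2S)-2-{4-[(tert-butyldimethylsilyl)oxy]phenyl}-5-hydroxy-7-methoxy-6-(3-methylbut-2-en-1-yl)-2,3-dihydro-4H-chromen-4-one | COc1cc2c(c(O)c1CC=C(C)C)C(=O)C[C@@H](c1ccc(O[Si](C)(C)C(C)(C)C)cc1)O2
F10 | step 2 | 2,6-dihydroxy-4-methoxy-3-(3-methylbut-2-en-1-yl)benzaldehyde | COc1cc(O)c(C=O)c(O)c1CC=C(C)C
A1 | alternative 1 | 2-iodo-5-methoxybenzene-1,3-diol | COc1cc(O)c(I)c(O)c1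
A2 | alternative 1 | carbon monoxide | [C-]#[O+]
A3 | alternative 1 | 1-ethynyl-4-(methoxymethoxy)benzene | C#Cc1ccc(OCOC)cc1
A4 | alternative 1 | 5-hydroxy-7-methoxy-2-[4-(methoxymethoxy)phenyl]-4H-chromen-4-one | COc1cc(O)c2c(=O)cc(-c3ccc(OCOC)cc3)oc2c1
A5 | alternative 2 | 3-{[4-(tert-butyldimethylsilyloxy)phenyl]methoxy}-2-(2-diazoacetyl)-5-methoxy-6-(3-methylbut-2-en-1-yl)phenyl acetate | COc1cc(OCc2ccc(O[Si](C)(C)C(C)(C)C)cc2)c(C(=O)C=[N+]=[N-])c(OC(C)=O)c1CC=C(C)C
A6 | alternative 2 | (2S)-2-{4-[(tert-butyldimethylsilyl)oxy]phenyl}-7-methoxy-6-(3-methylbut-2-en-1-yl)-4-oxo-3,4-dihydro-2H-chromen-5-yl acetate | COc1cc2c(c(OC(C)=O)c1CC=C(C)C)C(=O)C[C@@H](c1ccc(O[Si](C)(C)C(C)(C)C)cc1)O2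
A7 | alternative 3 | methyl 4-{(2S)-2-[4-(methoxymethoxy)phenyl]-4-oxo-3,4-dihydro-2H-pyran-6-yl}-2-(3-methylbut-2-en-1-yl)-3-oxobutanoate (epimers at the ester α-carbon) | COC(=O)C(CC=C(C)C)C(=O)CC1=CC(=O)C[C@@H](c2ccc(OCOC)cc2)O1
A8 | alternative 3 | (2S)-5,7-dihydroxy-2-[4-(methoxymethoxy)phenyl]-6-(3-methylbut-2-en-1-yl)-2,3-dihydro-4H-chromen-4-one | Oc1cc2c(c(O)c1CC=C(C)C)C(=O)C[C@@H](c1ccc(OCOC)cc1)O2
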